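**Count the remainder.** Take the green flask, which is the one asked about, and reckon how much coupling partner still stands at the asked time, counting one coupling partner into each product molecule.

in all of them: left-handed substrate 0.78 M; right-handed substrate 0.78 M; coupling partner 0.624 M (fed, over 50 min); free catalyst 3.9 mM

|  | added ligand | remark | time |
|---|---|---|---|
| green | 8.3 mM | the very flask that is asked about, followed so far; the fed solution adds 0.50 times the starting volume |  |
| red | 12 mM | run made earlier; the fed solution adds 0.50 times the starting volume |  |
| flask | 8.3 mM | the fed solution adds 0.50 times the starting volume | 8.0 h |

| run | time / h | left-handed product / % | right-handed product / % |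
|---|---|---|---|
| green | 0.333 | 0.7 | 0.7 |
| green | 0.667 | 2.7 | 4.0 |
| green | 1.50 | 6.9 | 9.3 |
| green | 4.00 | 12.2 | 17.3 |
| red | 0.250 | 0.9 | 0.6 |
| red | 0.667 | 2.8 | 3.3 |
| red | 1.33 | 6.0 | 7.1 |
| red | 3.00 | 9.8 | 13.3 |

(readings scatter by 0.5 percentage points)

* excess of left-handed product over right-handed product in the product at 25 min
* excess of left-handed product over right-handed product in the product at 8.0 h
* part of the left-handed substrate and right-handed substrate charged together that has reacted at 8.0 h

- free catalyst is single-handed; left-handed substrate and right-handed substrate are mirror images of each other, charged as a racemate, each of them at the stated concentration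
- every charge counts on the volume at the start, and the solution that is fed holds the whole dose
- an excess is the difference of the two amounts in percent of their sum
- an excess is below zero if the other one leads

**The cap.** Set [coupling partner] = 0.624 M against 0.78 M of each substrate, so that the products of the green flask can reach 40.0% of the substrate charged.

**Partner half-life.** Subtract both products from that cap: the green run keeps a remainder of 23.8% at 1.50 h and 10.5% at 4.00 h, and these two readings give the partner half-life, the time in which the remainder falls to half, as 2.12 h. Count 1.89 such half-lives from 4.00 h to 8.0 h, which leaves 2.84% of the substrate charged as unused capacity, or 7.09% of the partner's charge, so 37.2% has reacted.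

**The weak link.** Test the constant half-life, since a second-order fall through the same two remainders leaves 5.54% and gives 34.5%. Keep 37.2% as the reckoning and the other as its lower edge, because the coupling partner is the limiting reagent: the substrate left at the cap, 60.0%, stays the larger pool, which makes a pseudo-first-order fall the better guess.

**The check.** The forecast gave −8%, −18% and 35%, and said of the partner: “Neither first-order nor second-order decay in the remaining partner can be ruled out.” The simulated flask gives −26.5%, −20.2% and 37.9%.

    coupling partner + catalyst intermediate B → free catalyst + right-handed product (k = 209 M⁻¹ h⁻¹)
    coupling partner + catalyst intermediate A → free catalyst + left-handed product (k = 420 M⁻¹ h⁻¹)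
    free catalyst + right-handed substrate ⇌ catalyst intermediate B (K = 12.8 M⁻¹, k = 722 M⁻¹ h⁻¹)
    free catalyst + added ligand ⇌ idle complex (K = 510 M⁻¹, k = 358 M⁻¹ h⁻¹)
    free catalyst + left-handed substrate ⇌ catalyst intermediate A (K = 2.41 M⁻¹, k = 10400 M⁻¹ h⁻¹)
    left-handed substrate ⇌ right-handed substrate (k = 0.0923 h⁻¹)

**Richer neighbour.** Read the partner half-life again in the asked flask: coupling partner falls from 23.5% of its charge at 4.00 h to 5.5% at 8.0 h, which makes 1.91 h against the 2.12 h from the readings. Now charge a neighbour with 1.1 M of coupling partner, everything else as before: its cap is 70.5%, and the fraction 5.5% that the asked flask keeps at 8.0 h, taken over unchanged, gives 66.6% reacted. That neighbour stores 64.1% reacted at 8.0 h, with 9.2% of its coupling partner left.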